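**Retrosynthetic overview**

1. Target 10 is a 27-membered ring with lactone carbonyl C1, ketone C22, twenty CH2 (C2–C21) between them, and C23–C26 linking C22 to the ring oxygen. It is cut across the ring at a transannular C1–C22 bond, giving bicyclic hemiketal 9: a 22-membered carbocycle fused to a 7-membered oxepane (O, C1, C22, C23–C26). Oxidative scission of that shared bond is a 22 → 27 ring expansion that forms the lactone C1(=O)–O and the ketone C22=O together.
2. Hemiketal 9 is the ring tautomer of α-ketol 8. The C22–C23 bond of 8 comes from addition of a 4-(silyloxy)butyl Grignard reagent (from 5) to cyclodocosane-1,2-dione 4.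
3. Dione 4 comes from bis-silyl enediol ether 3, formed by acyloin closure (C1–C22) of dimethyl docosanedioate 2 (from diacid 1). Both carboxyl carbons of the C22 diacid become C1 and C22, so no desymmetrisation of the diacid and no end-to-end lactonisation is needed.
4. Ring order: 22-membered carbocycle (step 2), then the transient oxepane hemiketal and the 27-membered lactone (step 5).

Key step: step 5

Remark: the target has no stereocenter and is achiral, so no enantioselective step is required. Intermediates 7 and 8 are racemic and 9 is a diastereomer mixture; these stereocenters are destroyed in step 5.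
Remark: 3 is drawn as the Z enediol ether; its geometry is of no consequence because both sp2 carbons become carbonyl carbons in step 3.

**Step 1**
Reactants: 1 docosanedioic acid
Product: 2 dimethyl docosanedioate
Conditions: MeOH (excess), cat. H2SO4, toluene cosolvent, reflux
Reagents that add atoms: methanol, CO
Why: Fischer esterification driven by excess methanol converts both acid groups into the ester form that the sodium-mediated acyloin closure requires.

**Step 2**
Reactants: 2 dimethyl docosanedioate
Product: 3 (Z)-1,2-bis(trimethylsilyloxy)cyclodocos-1-ene
Conditions: Na dispersion (4.4 equiv), TMSCl (4.5 equiv), toluene, reflux, slow addition of 2; filter under argon, concentrate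
Reagents that add atoms: chlorotrimethylsilane, C[Si](C)(C)Cl
Why: Acyloin condensation in the Rühlmann variant joins the two ester carbons (C1–C22) on the sodium surface, a closure that is classically efficient for carbocycles of about twenty members, while TMSCl traps methoxide and the enediolate and so suppresses Dieckmann condensation.

**Step 3**
Reactants: 3 (Z)-1,2-bis(trimethylsilyloxy)cyclodocos-1-ene
Product: 4 cyclodocosane-1,2-dione
Conditions: Br2 (1.0 equiv), CH2Cl2, −78 °C → rt; evaporate
Reagents that add atoms: none
Why: Bromine attacks the electron-rich enediol bis-silyl ether and loss of two TMSBr gives the 1,2-diketone directly, the known oxidation of acyloin bis-silyl ethers, without passing through the free acyloin.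

**Step 4**
Reactants: 4 cyclodocosane-1,2-dione; 5 (4-bromobutoxy)(tert-butyl)dimethylsilane
Product: 8 2-hydroxy-2-(4-hydroxybutyl)cyclodocosan-1-one (racemic), via Grignard reagent 6 (not isolated), via TBS-protected ketol 7 (not isolated)
Conditions: 5, Mg, THF, rt; then LaCl3·2LiCl (1.0 equiv), 4 (1.0 equiv, Grignard 1.05 equiv added to the dione), THF, −78 → −40 °C; then 2 M aq HCl, THF, rt
Reagents that add atoms: none
Why: Lewis-acid-promoted Grignard 1,2-addition to one carbonyl of the 1,2-diketone forms the C22–C23 bond with enolisation suppressed, the resulting tertiary alkoxide shields the neighbouring carbonyl from a second addition, and aqueous acid then cleaves the primary TBS ether; C22 is formed racemic and is lost as a stereocenter in step 5.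

**Step 5**
Reactants: 8 2-hydroxy-2-(4-hydroxybutyl)cyclodocosan-1-one
Product: 10 22-keto-26-hexacosanolide (1-oxacycloheptacosane-2,23-dione), via bicyclic hemiketal 9 (not isolated)
Conditions: Pb(OAc)4 (1.1 equiv), dry CH2Cl2 (0.01 M), 0 °C → rt
Reagents that add atoms: none
Why: The primary hydroxyl on C26 adds to the C1 ketone of 8 (7-exo-trig) to give the α-hydroxy hemiketal 9, whose vicinal hydroxyls on C1 and C22 form a cyclic lead(IV) diester that collapses in a two-electron fragmentation of the C1–C22 bond. C1, already bonded to the C26 oxygen, becomes the lactone carbonyl and C22 becomes the ketone; this is a Criegee glycol cleavage, of the type known for α-ketols in the presence of alcohols (ester plus carbonyl compound) and for hemiketal diols of bicyclic enol ethers (ring-expanded keto lactones). The 27-membered ring is not closed end to end: it arises when the zero-atom bridge shared by the 22-membered carbocycle and the oxepane is cut, so the entropic penalty of a macrolactonisation is avoided. No stereocenter is formed and the two of 9 are destroyed. The step needs cleavage through the hemiketal rather than through capture of the C1 acyl fragment by an external nucleophile, and no oxidation of the primary alcohol. This should be secured by the aprotic solvent free of alcohols and water, by moderate dilution against intermolecular hemiketal formation, and by the much faster reaction of lead tetraacetate with 1,2-diols than with isolated primary alcohols at 0–20 °C.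

**Compound list**

1 | docosanedioic acid | OC(=O)CCCCCCCCCCCCCCCCCCCCC(=O)O | starting material
2 | dimethyl docosanedioate | COC(=O)CCCCCCCCCCCCCCCCCCCCC(=O)OC | intermediate
3 | (Z)-1,2-bis(trimethylsilyloxy)cyclodocos-1-ene | C[Si](C)(C)O/C1=C(\O[Si](C)(C)C)CCCCCCCCCCCCCCCCCCCC1 | intermediate
4 | cyclodocosane-1,2-dione | O=C1CCCCCCCCCCCCCCCCCCCCC1=O | intermediate
5 | (4-bromobutoxy)(tert-butyl)dimethylsilane | CC(C)(C)[Si](C)(C)OCCCCBr | starting material
6 | [4-(tert-butyldimethylsilyloxy)butyl]magnesium bromide | CC(C)(C)[Si](C)(C)OCCCC[Mg]Br | intermediate
7 | 2-[4-(tert-butyldimethylsilyloxy)butyl]-2-hydroxycyclodocosan-1-one (racemic) | CC(C)(C)[Si](C)(C)OCCCCC1(O)CCCCCCCCCCCCCCCCCCCCC1=O | intermediate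
8 | 2-hydroxy-2-(4-hydroxybutyl)cyclodocosan-1-one (racemic) | OCCCCC1(O)CCCCCCCCCCCCCCCCCCCCC1=O | intermediate
9 | 23-oxabicyclo[20.5.0]heptacosane-1,22-diol (bicyclic hemiketal of 8, diastereomer mixture, racemic) | OC12CCCCCCCCCCCCCCCCCCCCC1(O)CCCCO2 | intermediate
10 | 22-keto-26-hexacosanolide (1-oxacycloheptacosane-2,23-dione), achiral | O=C1CCCCCCCCCCCCCCCCCCCCC(=O)OCCCC1 | target

**Step count**

Total steps: 5. Longest linear sequence: 5 steps (1 → 2 → 3 → 4 → 8 → 10).

**Steps most likely to fail**

Step 5. The seven-membered hemiketal may be populated too little, so that cleavage of the open α-ketol with capture of the C1 acyl fragment by acetate or adventitious water outruns the ring-expanding pathway and gives ring-opened material or oligomeric esters. The fallback gives up the ring expansion for a seco-acid lactonisation. It sets out from 8: periodate cleavage of the α-ketol (NaIO4, THF/H2O, rt) should give 26-hydroxy-22-oxohexacosanoic acid F1. Treatment with 2,4,6-trichlorobenzoyl chloride and Et3N in THF should give the mixed anhydride, 26-hydroxy-22-oxohexacosanoic 2,4,6-trichlorobenzoic anhydride F2. Slow addition of F2 to DMAP in hot toluene at high dilution (Yamaguchi macrolactonisation) would close the 27-membered lactone and return to the route at 10.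

Step 4. The basic organometallic may enolise the diketone instead of adding, or add twice to give the bis-tertiary diol. The fallback reverses the polarity of the C22–C23 bond formation and bypasses the dione. It sets out from 3: MeLi (1.0 equiv, THF, 0 °C → rt) should cleave one silyl ether to give lithium (Z)-2-(trimethylsilyloxy)cyclodocos-1-en-1-olate F3. C-alkylation of this enolate with bromide 5 in THF/DMPU should give 2-[4-(tert-butyldimethylsilyloxy)butyl]-2-(trimethylsilyloxy)cyclodocosan-1-one F4. Aqueous HCl in THF would remove both silyl groups and return to the route at 8.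

Step 2. Intermolecular acyloin coupling to oligomers, or incomplete reduction on the heterogeneous sodium surface, may compete with ring closure. The fallback replaces the acyloin closure by a reductive carbonyl coupling. It sets out from 2: DIBAL-H (2.2 equiv, toluene, −78 °C) should give docosanedial F5. Low-valent titanium pinacol cyclisation (TiCl3(DME)1.5, Zn–Cu, DME, rt, slow addition at high dilution) should give cyclodocosane-1,2-diol F6 as a cis/trans mixture. Double Swern oxidation ((COCl)2, DMSO, Et3N, CH2Cl2, −78 °C) would return to the route at 4.

**Further compounds**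

F1 | step 5 | 26-hydroxy-22-oxohexacosanoic acid | OCCCCC(=O)CCCCCCCCCCCCCCCCCCCCC(=O)O
F2 | step 5 | 26-hydroxy-22-oxohexacosanoic 2,4,6-trichlorobenzoic anhydride | OCCCCC(=O)CCCCCCCCCCCCCCCCCCCCC(=O)OC(=O)c1c(Cl)cc(Cl)cc1Cl
F3 | step 4 | lithium (Z)-2-(trimethylsilyloxy)cyclodocos-1-en-1-olate | [Li+].[O-]/C1=C(\O[Si](C)(C)C)CCCCCCCCCCCCCCCCCCCC1
F4 | step 4 | 2-[4-(tert-butyldimethylsilyloxy)butyl]-2-(trimethylsilyloxy)cyclodocosan-1-one (racemic) | CC(C)(C)[Si](C)(C)OCCCCC1(O[Si](C)(C)C)CCCCCCCCCCCCCCCCCCCCC1=O
F5 | step 2 | docosanedial | O=CCCCCCCCCCCCCCCCCCCCCCC=O
F6 | step 2 | cyclodocosane-1,2-diol (cis/trans mixture) | OC1CCCCCCCCCCCCCCCCCCCCC1O
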